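**Plan** (chain numbered from the carboxyl carbon C1 to the aryl-bearing carbon C12)

- Cuts: last, the C7–C8 single bond (vinylic CH of the 6,7-alkene to the C8 methylene), giving fragment 1 (aryl C8–C12 acid as its N-acyloxyphthalimide, the extra acid carbon leaving as CO2) and fragment 2 (C1–C7 E-alkenyl iodide). Before that: aryl–C12 (Heck), C2=C3 (Wittig), C2–homoprenyl (ylide alkylation), C6–CH3 (alkyne carboalumination).
- Enabling feature: C8 is a primary carbon two atoms from the C10 carbinol, so C8–C12 plus one carboxyl carbon is the acid left when the 6,7-alkene of linalool is cleaved. C7 is the hydrogen-bearing end of a methyl-branched E-alkene, the pattern that syn-carboalumination/iodination of a 1-alkyne delivers. The only ring, the hydroquinone benzene ring, is bought; no ring is closed.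
- Forward order: aryl iodide (steps 1–2); linalool to silyl ether, acid, Heck product and phthalimide ester (steps 3–6); ylide and iodo-enal to the alkenyl iodide (steps 7–11); nickel-electrocatalytic decarboxylative alkenylation (step 12); one fluoride step removes every helper (step 13).
- Stereochemistry: C10 (S) comes from (S)-linalool and no bond to it is made or broken; 11E from Heck β-hydride elimination; 6E from syn-carboalumination, retained in iodination and coupling; 2E from the stabilised Wittig reaction.
- Helpers: phthalimide ester (lost in step 12); 2-(trimethylsilyl)ethyl ester, two aryl TBS ethers and the tertiary TES ether (all lost in step 13).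

Key step: step 12

Assumption: (S)-(+)-linalool (coriandrol) is taken as purchased in high enantiomeric purity.

**Step 1**
Reactants: 1 2-methylbenzene-1,4-diol
Product: 2 1,4-bis(tert-butyldimethylsilyloxy)-2-methylbenzene
Conditions: TBSCl (2.4 equiv), imidazole, DMF, rt
Reagents that add atoms: tert-butyldimethylsilyl chloride, CC(C)(C)[Si](C)(C)Cl
Why: Imidazole-promoted silylation (Corey protocol) should cap both phenols and mask the oxidation-prone hydroquinone as a fluoride-labile bis(silyl ether).

**Step 2**
Reactants: 2 1,4-bis(tert-butyldimethylsilyloxy)-2-methylbenzene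
Product: 3 1,4-bis(tert-butyldimethylsilyloxy)-2-iodo-5-methylbenzene
Conditions: NIS, CF3CO2H (cat.), MeCN, 0 °C → rt, dark
Reagents that add atoms: N-iodosuccinimide, O=C1CCC(=O)N1I
Why: Electrophilic aromatic iodination should occur para to the methyl group and ortho to a silyloxy group, the one position activated by two donors and not flanked by two substituents, as is usual for 2,5-dialkoxytoluenes.

**Step 3**
Reactants: 4 (S)-linalool
Product: 5 (3S)-3,7-dimethyl-3-(triethylsilyloxy)octa-1,6-diene
Conditions: TESOTf, 2,6-lutidine, CH2Cl2, −78 → 0 °C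
Reagents that add atoms: triethylsilyl trifluoromethanesulfonate, CC[Si](CC)(CC)OS(=O)(=O)C(F)(F)F
Why: Silyl triflate/lutidine silylation is the standard way to cap a hindered tertiary alcohol, and the ether later prevents lactonisation of the 4-oxygenated acid without touching the stereocentre.

**Step 4**
Reactants: 5 (3S)-3,7-dimethyl-3-(triethylsilyloxy)octa-1,6-diene
Product: 7 (4S)-4-methyl-4-(triethylsilyloxy)hex-5-enoic acid, via silyloxy aldehyde 6 (not isolated)
Conditions: O3 (1.0 equiv, calibrated stream), MeCN/H2O 9:1, 0 °C; then NaClO2, NaH2PO4, 0 °C → rt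
Reagents that add atoms: ozone, [O-][O+]=O; sodium chlorite, [Na+].[O-]Cl=O
Why: Ozone should attack the electron-rich trisubstituted alkene much faster than the hindered vinyl group beside the silyloxy carbon, aqueous ozonolysis gives the aldehyde without a reductant, and in situ Pinnick (chlorite) oxidation takes it to the acid with the hydrogen peroxide formed acting as hypochlorite scavenger.

**Step 5**
Reactants: 7 (4S)-4-methyl-4-(triethylsilyloxy)hex-5-enoic acid; 3 1,4-bis(tert-butyldimethylsilyloxy)-2-iodo-5-methylbenzene
Product: 8 (4S,5E)-6-[2,5-bis(tert-butyldimethylsilyloxy)-4-methylphenyl]-4-methyl-4-(triethylsilyloxy)hex-5-enoic acid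
Conditions: Pd(OAc)2 (5 mol %), P(o-tol)3 (10 mol %), Et3N (3 equiv), MeCN, 80 °C
Reagents that add atoms: none
Why: In this Mizoroki–Heck reaction the arylpalladium species should add its aryl group to the terminal alkene carbon, and because the neighbouring carbon is fully substituted the only β-hydrogen is the benzylic one, so syn β-hydride elimination can give only the E-styrene.

**Step 6**
Reactants: 8 (4S,5E)-6-[2,5-bis(tert-butyldimethylsilyloxy)-4-methylphenyl]-4-methyl-4-(triethylsilyloxy)hex-5-enoic acid
Product: 9 1,3-dioxoisoindolin-2-yl (4S,5E)-6-[2,5-bis(tert-butyldimethylsilyloxy)-4-methylphenyl]-4-methyl-4-(triethylsilyloxy)hex-5-enoate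
Conditions: N-hydroxyphthalimide, DIC, DMAP (cat.), CH2Cl2, rt; filtration through a short silica pad
Reagents that add atoms: N-hydroxyphthalimide, O=C1c2ccccc2C(=O)N1O
Why: Carbodiimide (Steglich-type) esterification of an unhindered primary acid with N-hydroxyphthalimide is routine and installs the redox-active group, the silyl ether blocking lactonisation.

**Step 7**
Reactants: 10 (triphenylphosphoranylidene)ketene; 11 2-(trimethylsilyl)ethanol
Product: 12 2-(trimethylsilyl)ethyl 2-(triphenyl-λ5-phosphanylidene)acetate
Conditions: toluene, 100 °C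
Reagents that add atoms: none
Why: Alcohols add across the ketene C=C of the Bestmann ylide to give ester-stabilised ylides, which here delivers the fluoride-cleavable ester with no by-product.

**Step 8**
Reactants: 12 2-(trimethylsilyl)ethyl 2-(triphenyl-λ5-phosphanylidene)acetate; 13 5-bromo-2-methylpent-2-ene
Product: 15 2-(trimethylsilyl)ethyl 6-methyl-2-(triphenyl-λ5-phosphanylidene)hept-5-enoate, via phosphonium bromide 14 (not isolated)
Conditions: NaI (10 mol %), MeCN, reflux; then aq. NaOH, CH2Cl2, 0 °C
Reagents that add atoms: none
Why: C-alkylation of an ester-stabilised ylide by a primary halide (SN2, helped by Finkelstein iodide catalysis) followed by deprotonation of the phosphonium salt is the classical way to an α-alkylated stabilised ylide.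

**Step 9**
Reactants: 16 pent-4-yn-1-ol
Product: 18 (E)-5-iodo-4-methylpent-4-en-1-ol, via alkenylalane 17 (not isolated)
Conditions: AlMe3 (3 equiv), Cp2ZrCl2 (25 mol %), CH2Cl2, 0 °C → rt; then I2, THF, −30 → 0 °C
Reagents that add atoms: trimethylaluminium, C[Al](C)C; iodine, II
Why: Negishi zirconium-catalysed carboalumination adds methyl and aluminium syn across the terminal alkyne with methyl on the internal carbon, and iodinolysis of the C–Al bond with retention should give the E-iodide only.

**Step 10**
Reactants: 18 (E)-5-iodo-4-methylpent-4-en-1-ol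
Product: 19 (E)-5-iodo-4-methylpent-4-enal
Conditions: Dess–Martin periodinane, CH2Cl2, 0 °C → rt; used crude
Reagents that add atoms: none
Why: Dess–Martin oxidation stops at the aldehyde under near-neutral conditions and leaves the alkenyl iodide untouched.

**Step 11**
Reactants: 19 (E)-5-iodo-4-methylpent-4-enal; 15 2-(trimethylsilyl)ethyl 6-methyl-2-(triphenyl-λ5-phosphanylidene)hept-5-enoate
Product: 20 2-(trimethylsilyl)ethyl (2E,6E)-7-iodo-6-methyl-2-(4-methylpent-3-en-1-yl)hepta-2,6-dienoate
Conditions: toluene, 80 °C
Reagents that add atoms: none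
Why: The Wittig reaction of an α-alkylated ester-stabilised ylide with an aliphatic aldehyde should strongly favour the enoate with the ester trans to the new chain, which is the 2E geometry required.

**Step 12**
Reactants: 9 1,3-dioxoisoindolin-2-yl (4S,5E)-6-[2,5-bis(tert-butyldimethylsilyloxy)-4-methylphenyl]-4-methyl-4-(triethylsilyloxy)hex-5-enoate (1.5 equiv); 20 2-(trimethylsilyl)ethyl (2E,6E)-7-iodo-6-methyl-2-(4-methylpent-3-en-1-yl)hepta-2,6-dienoate
Product: 21 2-(trimethylsilyl)ethyl (2E,6E,10S,11E)-12-[2,5-bis(tert-butyldimethylsilyloxy)-4-methylphenyl]-6,10-dimethyl-2-(4-methylpent-3-en-1-yl)-10-(triethylsilyloxy)dodeca-2,6,11-trienoate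
Conditions: NiCl2·6H2O (10 mol %), 2,2'-bipyridine (10 mol %), AgNO3 (30 mol %), LiCl, DMF, Mg anode, RVC cathode, constant current (about 3 F/mol), rt, undivided cell
Reagents that add atoms: none
Why: Cathodic reduction of the bipyridine complex of divalent nickel gives low-valent nickel that inserts into the C–I bond of 20 with retention of the E geometry, while single-electron transfer to the N-acyloxyphthalimide 9 expels phthalimide anion and CO2 to leave the primary C8 radical; capture of this radical by the alkenylnickel species and reductive elimination from trivalent nickel forge the C7–C8 bond, the Mg anode supplying the electrons. The closest known reaction type is the nickel-catalysed decarboxylative alkenylation of redox-active esters, run here in its electroreductive cross-electrophile form with a cathode coated by silver nanoparticles (from AgNO3) that keeps the catalyst alive. No ring is closed and no stereocentre is formed: C10 lies two carbons from the radical and is untouched, and the 6E geometry is fixed by stereoretentive oxidative addition and reductive elimination. The step needs cross- over homo-coupling, which the different activation modes of the two partners (two-electron for C–I, one-electron for the ester) should secure. It also needs the radical to ignore the alkenes of its own chain, and the substrate helps: the styrene double bond stands in a 4-pentenyl relationship to C8, so only slow 4-exo or 5-endo closures are open, and the enoate and remaining alkenes are trisubstituted and poor radical acceptors. Esters, silyl ethers and the electron-rich arene should be inert at the mild cathode potential.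

**Step 13**
Reactants: 21 2-(trimethylsilyl)ethyl (2E,6E,10S,11E)-12-[2,5-bis(tert-butyldimethylsilyloxy)-4-methylphenyl]-6,10-dimethyl-2-(4-methylpent-3-en-1-yl)-10-(triethylsilyloxy)dodeca-2,6,11-trienoate
Product: 22 (2E,6E,10S,11E)-12-(2,5-dihydroxy-4-methylphenyl)-10-hydroxy-6,10-dimethyl-2-(4-methylpent-3-en-1-yl)dodeca-2,6,11-trienoic acid
Conditions: TBAF (8 equiv), THF, 0 °C → rt, argon; aq. NH4Cl/Na2S2O4 work-up
Reagents that add atoms: none
Why: Fluoride-mediated desilylation cleaves both aryl silyl ethers and the tertiary triethylsilyl ether and fragments the 2-(trimethylsilyl)ethyl ester by β-elimination, all without acid, so the ionisation-prone tertiary styrenyl alcohol should survive and the reducing work-up keeps the hydroquinone from oxidising.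

**Compound list**

1 | 2-methylbenzene-1,4-diol (methylhydroquinone) | Cc1cc(O)ccc1O | starting material
2 | 1,4-bis(tert-butyldimethylsilyloxy)-2-methylbenzene | Cc1cc(O[Si](C)(C)C(C)(C)C)ccc1O[Si](C)(C)C(C)(C)C | intermediate
3 | 1,4-bis(tert-butyldimethylsilyloxy)-2-iodo-5-methylbenzene | Cc1cc(O[Si](C)(C)C(C)(C)C)c(I)cc1O[Si](C)(C)C(C)(C)C | intermediate
4 | (S)-linalool, (3S)-3,7-dimethylocta-1,6-dien-3-ol | CC(C)=CCC[C@](C)(O)C=C | starting material
5 | (3S)-3,7-dimethyl-3-(triethylsilyloxy)octa-1,6-diene | CC(C)=CCC[C@](C)(O[Si](CC)(CC)CC)C=C | intermediate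
6 | (4S)-4-methyl-4-(triethylsilyloxy)hex-5-enal | O=CCC[C@](C)(O[Si](CC)(CC)CC)C=C | intermediate
7 | (4S)-4-methyl-4-(triethylsilyloxy)hex-5-enoic acid | OC(=O)CC[C@](C)(O[Si](CC)(CC)CC)C=C | intermediate
8 | (4S,5E)-6-[2,5-bis(tert-butyldimethylsilyloxy)-4-methylphenyl]-4-methyl-4-(triethylsilyloxy)hex-5-enoic acid | OC(=O)CC[C@](C)(O[Si](CC)(CC)CC)/C=C/c1cc(O[Si](C)(C)C(C)(C)C)c(C)cc1O[Si](C)(C)C(C)(C)C | intermediate
9 | 1,3-dioxoisoindolin-2-yl (4S,5E)-6-[2,5-bis(tert-butyldimethylsilyloxy)-4-methylphenyl]-4-methyl-4-(triethylsilyloxy)hex-5-enoate | O=C(CC[C@](C)(O[Si](CC)(CC)CC)/C=C/c1cc(O[Si](C)(C)C(C)(C)C)c(C)cc1O[Si](C)(C)C(C)(C)C)ON1C(=O)c2ccccc2C1=O | intermediate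
10 | (triphenylphosphoranylidene)ketene | O=C=C=P(c1ccccc1)(c1ccccc1)c1ccccc1 | starting material
11 | 2-(trimethylsilyl)ethanol | C[Si](C)(C)CCO | starting material
12 | 2-(trimethylsilyl)ethyl 2-(triphenyl-λ5-phosphanylidene)acetate | C[Si](C)(C)CCOC(=O)C=P(c1ccccc1)(c1ccccc1)c1ccccc1 | intermediate
13 | 5-bromo-2-methylpent-2-ene | CC(C)=CCCBr | starting material
14 | [6-methyl-1-oxo-1-(2-(trimethylsilyl)ethoxy)hept-5-en-2-yl]triphenylphosphonium bromide | CC(C)=CCCC(C(=O)OCC[Si](C)(C)C)[P+](c1ccccc1)(c1ccccc1)c1ccccc1.[Br-] | intermediate
15 | 2-(trimethylsilyl)ethyl 6-methyl-2-(triphenyl-λ5-phosphanylidene)hept-5-enoate | CC(C)=CCCC(C(=O)OCC[Si](C)(C)C)=P(c1ccccc1)(c1ccccc1)c1ccccc1 | intermediate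
16 | pent-4-yn-1-ol | OCCCC#C | starting material
17 | dimethylaluminium (E)-5-(dimethylalumanyl)-4-methylpent-4-en-1-olate | C[Al](C)OCCC/C(C)=C/[Al](C)C | intermediate
18 | (E)-5-iodo-4-methylpent-4-en-1-ol | OCCC/C(C)=C/I | intermediate
19 | (E)-5-iodo-4-methylpent-4-enal | O=CCC/C(C)=C/I | intermediate
20 | 2-(trimethylsilyl)ethyl (2E,6E)-7-iodo-6-methyl-2-(4-methylpent-3-en-1-yl)hepta-2,6-dienoate | CC(C)=CCC/C(=C\CC/C(C)=C/I)C(=O)OCC[Si](C)(C)C | intermediate
21 | 2-(trimethylsilyl)ethyl (2E,6E,10S,11E)-12-[2,5-bis(tert-butyldimethylsilyloxy)-4-methylphenyl]-6,10-dimethyl-2-(4-methylpent-3-en-1-yl)-10-(triethylsilyloxy)dodeca-2,6,11-trienoate | CC(C)=CCC/C(=C\CC/C(C)=C/CC[C@](C)(O[Si](CC)(CC)CC)/C=C/c1cc(O[Si](C)(C)C(C)(C)C)c(C)cc1O[Si](C)(C)C(C)(C)C)C(=O)OCC[Si](C)(C)C | intermediate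
22 | (2E,6E,10S,11E)-12-(2,5-dihydroxy-4-methylphenyl)-10-hydroxy-6,10-dimethyl-2-(4-methylpent-3-en-1-yl)dodeca-2,6,11-trienoic acid | CC(C)=CCC/C(=C\CC/C(C)=C/CC[C@](C)(O)/C=C/c1cc(O)c(C)cc1O)C(=O)O | target

**Totals**

Total step count: 13. Longest linear sequence: 6 steps (steps 3, 4, 5, 6, 12, 13).

**Steps most likely to fail**

Step 12. The redox-active ester may be reduced and lose CO2 faster than the alkenylnickel species forms, so that the primary radical is quenched by hydrogen abstraction or dimerises, and the cathode may passivate. The fallback replaces the radical coupling by a two-electron cross-coupling. Setting out from 9, light-driven decarboxylative borylation (bis(catecholato)diboron, DMAc, blue light; then pinacol, Et3N) would give 2-[(3S,4E)-5-[2,5-bis(tert-butyldimethylsilyloxy)-4-methylphenyl]-3-methyl-3-(triethylsilyloxy)pent-4-en-1-yl]-4,4,5,5-tetramethyl-1,3,2-dioxaborolane F1. A B-alkyl Suzuki–Miyaura coupling of this boronate with 20 (PdCl2(dppf), Ag2O, K2CO3, THF, 65 °C) should proceed with retention of the alkene geometry and come back to the route at 21.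

Step 5. Carbopalladation of a vinyl group beside a fully substituted silyloxy carbon may be slow, which would let β-silyloxy elimination, desilylation or palladium-hydride double-bond migration compete. The fallback makes the styrene bond by olefin cross-metathesis instead. Setting out from 3, Stille vinylation (tributyl(vinyl)stannane, Pd(PPh3)4, toluene, 90 °C) would give 1,4-bis(tert-butyldimethylsilyloxy)-2-ethenyl-5-methylbenzene F2. Cross-metathesis of this styrene with 7 (second-generation Hoveyda–Grubbs catalyst, CH2Cl2, 40 °C, ethylene swept out) should give the E-alkene and come back to the route at 8.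

Step 8. SN2 alkylation of the weakly nucleophilic stabilised ylide by an unactivated primary bromide may be sluggish, with proton transfer between the salt and unreacted ylide and E2 elimination of the halide draining material. The fallback builds the same ylide by C-acylation rather than C-alkylation. Setting out from 13, quaternisation with PPh3 (MeCN, reflux) would give (4-methylpent-3-en-1-yl)triphenylphosphonium bromide F3. Deprotonation with NaN(SiMe3)2 (2 equiv, THF, −78 °C) and acylation of the resulting non-stabilised ylide with 4-nitrophenyl 2-(trimethylsilyl)ethyl carbonate would come back to the route at 15, step 7 then being unnecessary.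

**Further compounds**
F1 | step 12 | 2-[(3S,4E)-5-[2,5-bis(tert-butyldimethylsilyloxy)-4-methylphenyl]-3-methyl-3-(triethylsilyloxy)pent-4-en-1-yl]-4,4,5,5-tetramethyl-1,3,2-dioxaborolane | CC1(C)OB(CC[C@](C)(O[Si](CC)(CC)CC)/C=C/c2cc(O[Si](C)(C)C(C)(C)C)c(C)cc2O[Si](C)(C)C(C)(C)C)OC1(C)C
F2 | step 5 | 1,4-bis(tert-butyldimethylsilyloxy)-2-ethenyl-5-methylbenzene | C=Cc1cc(O[Si](C)(C)C(C)(C)C)c(C)cc1O[Si](C)(C)C(C)(C)C
F3 | step 8 | (4-methylpent-3-en-1-yl)triphenylphosphonium bromide | CC(C)=CCC[P+](c1ccccc1)(c1ccccc1)c1ccccc1.[Br-]
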